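**Remark:** Ring positions are counted from the carbonyl-bearing carbon (C1) of each ring; ring A is the acyl ring and ring B the phenolic ring. Orsellinic acid, methyl β-orsellinate and all reagents named are taken as commercial.

## Structural features

The target is a depside with two benzene rings and no stereocentre: ring A is a 3-carboxy-2-hydroxy-4-methoxy-6-methylbenzoyl unit and ring B is the methyl 2,4-dihydroxy-3,6-dimethylbenzoate unit. The rings are joined by one aryl ester bond from the C1 carbonyl of ring A to O4 of ring B. Ring A carries two carboxyl carbons, on C1 and C3, both ortho to the C2 hydroxyl; one must end as the aryl ester and the other as the free acid, while the methyl ester on C1 of ring B must stay untouched. The fragile groups are the aryl ester (its phenoxide leaves readily under hydroxide, alkoxide or amine attack), the ortho-hydroxy acid of ring A (prone to decarboxylation under heat or strong acid) and the methyl ester. The real difficulty is the depside bond: the acyl carbon of ring A is flanked by C2–O and C6–CH3, so addition of a phenol to it is slow and forcing acylation endangers the rest. A second difficulty is regiochemical: the C3 carbon of ring A must go between O2 and O4 and not to C5, and the 4-OH of each ring must be told apart from its hydrogen-bonded 2-OH. The key step uses the fact that C4 of ring B has only one ortho substituent (the C3 methyl), hydrogen on C5 and the ester para on C1; bonding the ring A carboxylate oxygen to this carbon leaves the crowded carbonyl carbon untouched.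

## Logic of the disconnections

**15 to 14.** The two O–CH2Ph bonds on O2 of ring A and O2 of ring B are restored. Both phenols must be masked through the copper step and the oxidation, and benzyl ethers come off by neutral hydrogenolysis, which an aryl ester tolerates. The gain is that all earlier chemistry runs on non-acidic, non-chelating ethers. The demand is a deprotection at room temperature without acid or base.

**14 to 13.** The C3 carboxyl of ring A is taken back to an aldehyde. Ring A may hold only one carboxylic acid at the coupling stage, so the C3 carbon is carried as a non-nucleophilic placeholder of lower oxidation level. The demand is a chlorite oxidation of a di-ortho-alkoxy aldehyde that does not chlorinate two electron-rich rings.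

**13 to 7 and 12.** The O–C4 bond of ring B is cut. This is the only bond between the halves that can be made without a nucleophile entering the di-ortho-substituted carbonyl of ring A. The gain is two benzene building blocks of similar size and a convergent route. The demand is that the carboxylate of 7 is the only oxygen nucleophile present and that boron sits on C4 of 12 and nowhere else.

**7 to 6.** The ester O–allyl bond is restored. The C1 carboxyl must be masked while C3 is formylated and O2 benzylated, and the mask must later leave in the presence of an aldehyde and an aryl benzyl ether. A methyl ester is a poor choice here: saponification of a di-ortho-substituted ester needs hot hydroxide, which the non-enolisable aldehyde would not survive cleanly, and iodide dealkylation (LiI) would compete at the benzyl ether, whose phenoxide is stabilised by two ortho carbonyl groups. An allyl ester is cleaved at the O–allyl bond by zerovalent palladium under neutral conditions. The demand is an allyl scavenger that does not condense with the aldehyde.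

**6 to 5.** The O2–benzyl bond of ring A is cut. Benzylation is placed after formylation because the free phenol is needed to direct the formyl group. The demand is alkylation of a hindered, doubly hydrogen-bonded phenol.

**5 to 3.** The C3–CHO bond is cut. Electrophilic formylation directed by O2 is the shortest way to put a carbon between O2 and O4. The demand is attack at C3 and not at C5.

**3 to 2 to 1.** The O4–CH3 bond and the ester O–allyl bond are cut in turn. Both alkylations rely on the acidity order carboxylic acid > 4-OH > hydrogen-bonded 2-OH, so each base picks one site. The gain is that the whole ring A carbon pattern comes from one commercial acid.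

**12 to 10 (through 11).** The C4–B bond is cut. Ring B already carries oxygen at C4, so ipso exchange of a triflate for boron fixes the position of the future depside oxygen. The demand is a borylation next to one ortho methyl and a clean release of the free boronic acid.

**10 to 9 to 8.** The O2–benzyl bond and the O4–S bond are cut. The 4-OH is sulfonylated first because it is the more acidic and accessible hydroxyl; the 2-OH is benzylated afterwards. The demand is that the triflate survives the carbonate alkylation.

## Other disconnections considered

**Alternative 1:** The cut is the C1–C6 bond of ring A, so ring A is built last on a preformed ester. In the forward sense the triketo ester A2, the 4-O-(3,5,7-trioxooctanoyl) derivative of 8, would undergo aldol closure under mild base (chain carbon 2 onto the C7 ketone), followed by dehydration and enolisation to the depside A1.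
- In its favour: the ester bond is made on an unhindered aliphatic acyl group, for instance by trapping an acylketene with the 4-OH of 8. On this point it is the equal of the chosen plan, since the hindered acylation is avoided in both. It also needs no protecting groups and no metal, which is better than the chosen plan.
- Against it: A1 lacks both the C3 carboxyl and the O4 methyl of ring A. After ring closure, ring A would still need selective O4-methylation, then formylation at C3 in competition with C5 of ring A and C5 of ring B, then oxidation. The aryl β-keto ester of A2 is also an activated ester: an enol oxygen can close onto it with loss of the ring B phenoxide to give a pyranone, in competition with the aldol.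
- Comparison: on structure the chosen plan carries every ring A substituent into the coupling, whereas here the hardest regiochemical problem is moved to the end, onto the most valuable intermediate. On mechanism the aldol is simple but competes with acyl transfer. On step economy the polyketide acyl donor plus three post-cyclisation steps make it no shorter.

**Alternative 2:** The cuts are the C1–C2 and C5–C6 bonds of ring A. The aryl but-2-ynoate A4 (from 8 and an unhindered alkynoic acid) would react with the silyl ketene acetal diene A5. The CH2 terminus of A5 should bond to the methyl-bearing alkyne carbon and the acetal carbon to the ester-bearing one; 1,4-elimination of the benzyloxy group as its alcohol and loss of silicon would give the depside A3.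
- In its favour: A3 has every ring A substituent at the right position and oxidation level, with the C3 carboxyl as a benzyl ester and the 2-OH free. One hydrogenolysis would finish the synthesis, against two steps after the key step in the chosen plan; this is better. The ester bond is again formed on an unhindered acid (equal), and the polarisation of both partners predicts the required regiochemistry.
- Against it: a β-methyl ynoate is a sluggish dienophile. A5 carries an ester on its central carbon, which lowers its nucleophilicity and makes it moisture-sensitive. The heating needed invites acyl transfer from the aryl ester of A4 to the ketene acetal, and the elimination must lose the benzyloxy group rather than the silyloxy group.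
- Comparison: on structure this is the most direct construction. On mechanism it rests on a cycloaddition of two deactivated, hindered partners, whereas the chosen plan rests on isolable, stable intermediates. On step economy it would be clearly shorter (about six steps) if the annulation proceeds; the chosen plan trades length for reliability.

**Alternative 3:** The cuts are the C1–C(=O) bond and the C(=O)–O bond. The ring A aryl bromide A7, carbon monoxide A8 and the 4-OH of 8 would combine under Pd(OAc)2 and Xantphos to give the depside A6.
- In its favour: ring B is used as 8 itself, without triflation, benzylation or borylation; that is three steps fewer on that branch and better than the chosen plan. A6 needs only one hydrogenolysis to reach the target, also better. The acyl carbon arrives as A8, so no ester on C1 of ring A has to be unmasked.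
- Against it: A7 is an electron-rich bromide flanked by a benzyloxy group and a methyl group, so oxidative addition to zerovalent palladium should be slow. The acyl palladium intermediate must then be captured at its hindered carbonyl carbon by a weakly nucleophilic phenoxide, so the steric problem of the depside bond returns, and reduction of the bromide competes. Regioselective access to A7 poses the same C3-versus-C5 question as the formylation in the chosen plan, and A8 is a toxic gas.
- Comparison: on structure both plans are convergent two-ring couplings. On mechanism the chosen plan forms its bond at the unhindered C4 of ring B, whereas this one still forms it at the crowded acyl carbon. On step economy this alternative is shorter if the carbonylation works.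

Key step: step 9

## Route

**Step 1**
Reactants: 1 orsellinic acid (2,4-dihydroxy-6-methylbenzoic acid)
Product: 2 prop-2-en-1-yl 2,4-dihydroxy-6-methylbenzoate (allyl orsellinate)
Conditions: allyl bromide (1.05 equiv), KHCO3 (1.1 equiv), DMF, rt
Reagents that add atoms: allyl bromide, C=CCBr
Why: Carboxylate O-alkylation (SN2): KHCO3 deprotonates only the carboxylic acid, so the carboxylate is alkylated and both phenols stay free; room temperature avoids decarboxylation of the ortho-hydroxy acid.

**Step 2**
Reactants: 2 prop-2-en-1-yl 2,4-dihydroxy-6-methylbenzoate
Product: 3 prop-2-en-1-yl 2-hydroxy-4-methoxy-6-methylbenzoate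
Conditions: MeI (1.1 equiv), K2CO3 (1.2 equiv), acetone, rt to 40 °C
Reagents that add atoms: iodomethane, CI
Why: Williamson etherification; the 2-OH is locked in a hydrogen bond to the ester carbonyl, so the more acidic and accessible 4-OH is the one methylated by one equivalent of MeI.

**Step 3**
Reactants: 3 prop-2-en-1-yl 2-hydroxy-4-methoxy-6-methylbenzoate
Product: 5 prop-2-en-1-yl 3-formyl-2-hydroxy-4-methoxy-6-methylbenzoate, via alpha-chloro ether 4 (not isolated)
Conditions: TiCl4 (2.2 equiv), Cl2CHOMe (1.2 equiv), CH2Cl2, −20 to 0 °C; then 1 M aq. HCl, rt
Reagents that add atoms: dichloromethyl methyl ether, COC(Cl)Cl; water, O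
Why: Rieche formylation; TiCl4 turns the phenol into an aryloxytitanium species that delivers the chloro(methoxy)carbenium ion to C3, the only free position ortho to O2 (also ortho to OMe and para to the C6 methyl), and aqueous acid hydrolyses 4 to the aldehyde.

**Step 4**
Reactants: 5 prop-2-en-1-yl 3-formyl-2-hydroxy-4-methoxy-6-methylbenzoate
Product: 6 prop-2-en-1-yl 2-(benzyloxy)-3-formyl-4-methoxy-6-methylbenzoate
Conditions: BnBr (1.3 equiv), K2CO3 (2 equiv), DMF, 50 °C
Reagents that add atoms: benzyl bromide, BrCc1ccccc1
Why: Williamson etherification of the doubly hydrogen-bonded phenoxide in a dipolar aprotic solvent; the aldehyde is non-enolisable and the allyl ester is inert to carbonate.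

**Step 5**
Reactants: 6 prop-2-en-1-yl 2-(benzyloxy)-3-formyl-4-methoxy-6-methylbenzoate
Product: 7 2-(benzyloxy)-3-formyl-4-methoxy-6-methylbenzoic acid
Conditions: Pd(PPh3)4 (3 mol%), sodium 4-methylbenzenesulfinate (1.2 equiv), THF/MeOH, rt; then 1 M aq. HCl
Reagents that add atoms: none
Why: Tsuji–Trost deallylation; zerovalent palladium ionises the O–allyl bond to a π-allyl complex and the carboxylate, and the sulfinate traps the allyl group as a sulfone, so the hindered ester is cleaved under neutral conditions without touching the benzyl ether, the methyl ether or the aldehyde.

**Step 6**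
Reactants: 8 methyl 2,4-dihydroxy-3,6-dimethylbenzoate (methyl β-orsellinate)
Product: 9 methyl 2-hydroxy-3,6-dimethyl-4-{[(trifluoromethyl)sulfonyl]oxy}benzoate
Conditions: PhNTf2 (1.05 equiv), Et3N (1.5 equiv), DMAP (5 mol%), CH2Cl2, 0 °C to rt
Reagents that add atoms: N-phenylbis(trifluoromethanesulfonimide), O=S(=O)(N(c1ccccc1)S(=O)(=O)C(F)(F)F)C(F)(F)F
Why: Phenol O-sulfonylation with a mild triflyl donor; the 4-OH is more acidic and less hindered than the 2-OH, which is hydrogen-bonded to the ester and flanked by two substituents.

**Step 7**
Reactants: 9 methyl 2-hydroxy-3,6-dimethyl-4-{[(trifluoromethyl)sulfonyl]oxy}benzoate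
Product: 10 methyl 2-(benzyloxy)-3,6-dimethyl-4-{[(trifluoromethyl)sulfonyl]oxy}benzoate
Conditions: BnBr (1.3 equiv), K2CO3 (1.5 equiv), DMF, rt to 40 °C
Reagents that add atoms: benzyl bromide, BrCc1ccccc1
Why: Williamson etherification of the remaining phenol; an aryl triflate tolerates carbonate in DMF at low temperature, and benzyl bromide is reactive enough for the hindered phenoxide.

**Step 8**
Reactants: 10 methyl 2-(benzyloxy)-3,6-dimethyl-4-{[(trifluoromethyl)sulfonyl]oxy}benzoate
Product: 12 methyl 2-(benzyloxy)-4-borono-3,6-dimethylbenzoate, via pinacol boronate 11 (not isolated)
Conditions: B2pin2 (1.2 equiv), PdCl2(dppf) (3 mol%), KOAc (3 equiv), 1,4-dioxane, 85 °C; filter, concentrate; then NaIO4 (3 equiv), NH4OAc (3 equiv), acetone/H2O, rt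
Reagents that add atoms: bis(pinacolato)diboron, CC1(C)OB(B2OC(C)(C)C(C)(C)O2)OC1(C)C; water, O
Why: Miyaura borylation (oxidative addition of the aryl triflate to zerovalent palladium, acetate-assisted transmetalation with the diboron, reductive elimination) followed by hydrolysis of 11, driven by periodate cleavage of the released pinacol; ipso substitution puts boron on C4 only.

**Step 9**
Reactants: 7 2-(benzyloxy)-3-formyl-4-methoxy-6-methylbenzoic acid; 12 methyl 2-(benzyloxy)-4-borono-3,6-dimethylbenzoate
Product: 13 methyl 2-(benzyloxy)-4-{[2-(benzyloxy)-3-formyl-4-methoxy-6-methylbenzoyl]oxy}-3,6-dimethylbenzoate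
Conditions: 12 (2 equiv), Cu(OTf)2 (0.4 equiv), urea (1 equiv), EtOAc, 60 °C, open to air
Reagents that add atoms: none
Why: Chan–Lam-type oxidative C–O coupling with a carboxylic acid as the oxygen nucleophile. Acid 7 exchanges onto Cu(OTf)2 to give a divalent copper carboxylate, with urea as a weak neutral ligand in place of an amine base. The aryl group of 12 then transmetalates from boron to copper, and oxidation by a second divalent copper centre or by O2 gives a trivalent aryl copper carboxylate. C–O reductive elimination releases 13 and monovalent copper, which air reoxidises. The new bond is O–C4 of ring B, at a carbon with one ortho methyl and one ortho hydrogen, so the carbonyl of ring A between C2–OBn and C6–CH3 never has to accept a nucleophile. No ring is closed and no stereocentre is formed. Chemoselectivity rests on the carboxylic acid being the only O–H in either partner (both phenols are benzyl ethers and the aldehyde is non-enolisable), and the position of attachment is fixed by ipso substitution at the C–B bond. The excess of 12 covers losses to protodeboronation and oxidative homocoupling.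

**Step 10**
Reactants: 13 methyl 2-(benzyloxy)-4-{[2-(benzyloxy)-3-formyl-4-methoxy-6-methylbenzoyl]oxy}-3,6-dimethylbenzoate
Product: 14 2-(benzyloxy)-3-{[3-(benzyloxy)-4-(methoxycarbonyl)-2,5-dimethylphenoxy]carbonyl}-6-methoxy-4-methylbenzoic acid
Conditions: NaClO2 (3 equiv), NaH2PO4 (3 equiv), 2-methylbut-2-ene (10 equiv), t-BuOH/THF/H2O, 0 °C to rt
Reagents that add atoms: sodium chlorite, [Na+].[O-]Cl=O
Why: Pinnick oxidation; chlorous acid adds to the aldehyde and fragments to the acid and hypochlorous acid, which the alkene traps before it can chlorinate the electron-rich rings, and the buffered, mildly acidic medium leaves both esters and both benzyl ethers intact.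

**Step 11**
Reactants: 14 2-(benzyloxy)-3-{[3-(benzyloxy)-4-(methoxycarbonyl)-2,5-dimethylphenoxy]carbonyl}-6-methoxy-4-methylbenzoic acid
Product: 15 2-hydroxy-3-{[3-hydroxy-4-(methoxycarbonyl)-2,5-dimethylphenoxy]carbonyl}-6-methoxy-4-methylbenzoic acid (the target)
Conditions: H2 (1 atm), Pd/C (10 wt%), EtOAc, rt
Reagents that add atoms: none
Why: Catalytic hydrogenolysis of both aryl benzyl ethers; the aryl ester, the methyl ester and the carboxylic acid are inert, and neutral conditions at room temperature avoid transesterification and decarboxylation.

## Compound list

1 | orsellinic acid (2,4-dihydroxy-6-methylbenzoic acid) | OC(=O)c1c(C)cc(O)cc1O | starting material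
2 | prop-2-en-1-yl 2,4-dihydroxy-6-methylbenzoate | C=CCOC(=O)c1c(C)cc(O)cc1O | intermediate
3 | prop-2-en-1-yl 2-hydroxy-4-methoxy-6-methylbenzoate | C=CCOC(=O)c1c(C)cc(OC)cc1O | intermediate
4 | prop-2-en-1-yl 3-[chloro(methoxy)methyl]-2-hydroxy-4-methoxy-6-methylbenzoate (racemic, not isolated) | C=CCOC(=O)c1c(C)cc(OC)c(C(Cl)OC)c1O | intermediate
5 | prop-2-en-1-yl 3-formyl-2-hydroxy-4-methoxy-6-methylbenzoate | C=CCOC(=O)c1c(C)cc(OC)c(C=O)c1O | intermediate
6 | prop-2-en-1-yl 2-(benzyloxy)-3-formyl-4-methoxy-6-methylbenzoate | C=CCOC(=O)c1c(C)cc(OC)c(C=O)c1OCc1ccccc1 | intermediate
7 | 2-(benzyloxy)-3-formyl-4-methoxy-6-methylbenzoic acid | OC(=O)c1c(C)cc(OC)c(C=O)c1OCc1ccccc1 | intermediate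
8 | methyl 2,4-dihydroxy-3,6-dimethylbenzoate (methyl β-orsellinate) | COC(=O)c1c(C)cc(O)c(C)c1O | starting material
9 | methyl 2-hydroxy-3,6-dimethyl-4-{[(trifluoromethyl)sulfonyl]oxy}benzoate | COC(=O)c1c(C)cc(OS(=O)(=O)C(F)(F)F)c(C)c1O | intermediate
10 | methyl 2-(benzyloxy)-3,6-dimethyl-4-{[(trifluoromethyl)sulfonyl]oxy}benzoate | COC(=O)c1c(C)cc(OS(=O)(=O)C(F)(F)F)c(C)c1OCc1ccccc1 | intermediate
11 | methyl 2-(benzyloxy)-3,6-dimethyl-4-(4,4,5,5-tetramethyl-1,3,2-dioxaborolan-2-yl)benzoate (not isolated) | COC(=O)c1c(C)cc(B2OC(C)(C)C(C)(C)O2)c(C)c1OCc1ccccc1 | intermediate
12 | methyl 2-(benzyloxy)-4-borono-3,6-dimethylbenzoate | COC(=O)c1c(C)cc(B(O)O)c(C)c1OCc1ccccc1 | intermediate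
13 | methyl 2-(benzyloxy)-4-{[2-(benzyloxy)-3-formyl-4-methoxy-6-methylbenzoyl]oxy}-3,6-dimethylbenzoate | COC(=O)c1c(C)cc(OC(=O)c2c(C)cc(OC)c(C=O)c2OCc2ccccc2)c(C)c1OCc1ccccc1 | intermediate
14 | 2-(benzyloxy)-3-{[3-(benzyloxy)-4-(methoxycarbonyl)-2,5-dimethylphenoxy]carbonyl}-6-methoxy-4-methylbenzoic acid | COC(=O)c1c(C)cc(OC(=O)c2c(C)cc(OC)c(C(=O)O)c2OCc2ccccc2)c(C)c1OCc1ccccc1 | intermediate
15 | 2-hydroxy-3-{[3-hydroxy-4-(methoxycarbonyl)-2,5-dimethylphenoxy]carbonyl}-6-methoxy-4-methylbenzoic acid | COC(=O)c1c(C)cc(OC(=O)c2c(C)cc(OC)c(C(=O)O)c2O)c(C)c1O | target

## Step count and least certain steps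

Total step count: 11. Longest linear sequence: 8 (steps 1 to 5, then 9 to 11); the ring B branch (steps 6 to 8) joins at step 9.

**Step 9 (key step).** The likeliest failure is slow ligand exchange and transmetalation at the crowded carboxylate, so that the boronic acid is consumed by protodeboronation, oxidative homocoupling or oxidation to the phenol before the C–O bond forms; slow air oxidation of the aldehyde is a lesser concern. The fallback sets out from 7 and 12 and returns at 13, and it forms the same ester from the acyl side by known depside chemistry. Compound 12 would be oxidised with aqueous H2O2 to methyl 2-(benzyloxy)-4-hydroxy-3,6-dimethylbenzoate F1. Acid 7 would be activated in toluene with trifluoroacetic anhydride as 2-(benzyloxy)-3-formyl-4-methoxy-6-methylbenzoic trifluoroacetic anhydride F2. This mixed anhydride reacts through an acylium-like species that a di-ortho-substituted aroyl group forms readily, and it should acylate F1 to give 13.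

**Step 3.** The risk is incomplete regiocontrol, with part of the electrophile entering at C5 (para to O2, ortho to the methoxy group), and some loss of the O4 methyl under the Lewis acid. The fallback sets out from 2 and returns at 5 by reversing the order of events. Compound 2 would be formylated under the same Rieche conditions while both hydroxyls are free, so that C3 lies between two titanium-bound oxygens and the aldehyde is held by two hydrogen bonds; this would give prop-2-en-1-yl 3-formyl-2,4-dihydroxy-6-methylbenzoate F3. Methylation of F3 with MeI and K2CO3 should then take place at the less hindered 4-OH to give 5.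

**Step 7.** The risk is that alkylation of the hindered, hydrogen-bonded phenoxide is slow enough for triflyl transfer between phenoxides, or carbonate-induced S–O cleavage, to compete. The fallback sets out from 9 and returns at 11, with the benzyl group introduced after the triflate has gone. Compound 9 would be borylated with the phenol free (B2pin2, PdCl2(dppf), KOAc) to methyl 2-hydroxy-3,6-dimethyl-4-(4,4,5,5-tetramethyl-1,3,2-dioxaborolan-2-yl)benzoate F4. F4 would then be benzylated with BnBr and K2CO3 to give 11, which would be isolated and hydrolysed to 12 as in step 8.

**Step 8.** The risk lies in the second stage: incomplete cleavage of the pinacol ester, or protodeboronation and difficult purification of the free boronic acid after the oxidative work-up. The fallback sets out from 11 (isolated after the borylation) and returns at 12 without an oxidant. Transesterification with diethanolamine in ether should precipitate methyl 2-(benzyloxy)-4-(1,3,6,2-dioxazaborocan-2-yl)-3,6-dimethylbenzoate F5. Brief treatment of F5 with dilute aqueous HCl would then release 12.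

## Further compounds

F1 | step 9 | methyl 2-(benzyloxy)-4-hydroxy-3,6-dimethylbenzoate | COC(=O)c1c(C)cc(O)c(C)c1OCc1ccccc1
F2 | step 9 | 2-(benzyloxy)-3-formyl-4-methoxy-6-methylbenzoic trifluoroacetic anhydride | O=C(OC(=O)C(F)(F)F)c1c(C)cc(OC)c(C=O)c1OCc1ccccc1
F3 | step 3 | prop-2-en-1-yl 3-formyl-2,4-dihydroxy-6-methylbenzoate | C=CCOC(=O)c1c(C)cc(O)c(C=O)c1O
F4 | step 7 | methyl 2-hydroxy-3,6-dimethyl-4-(4,4,5,5-tetramethyl-1,3,2-dioxaborolan-2-yl)benzoate | COC(=O)c1c(C)cc(B2OC(C)(C)C(C)(C)O2)c(C)c1O
F5 | step 8 | methyl 2-(benzyloxy)-4-(1,3,6,2-dioxazaborocan-2-yl)-3,6-dimethylbenzoate | COC(=O)c1c(C)cc(B2OCCNCCO2)c(C)c1OCc1ccccc1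
A1 | alternative 1 | methyl 4-[(2,4-dihydroxy-6-methylbenzoyl)oxy]-2-hydroxy-3,6-dimethylbenzoate | COC(=O)c1c(C)cc(OC(=O)c2c(C)cc(O)cc2O)c(C)c1O
A2 | alternative 1 | methyl 2-hydroxy-3,6-dimethyl-4-[(3,5,7-trioxooctanoyl)oxy]benzoate | COC(=O)c1c(C)cc(OC(=O)CC(=O)CC(=O)CC(C)=O)c(C)c1O
A3 | alternative 2 | methyl 4-{[3-(benzyloxycarbonyl)-2-hydroxy-4-methoxy-6-methylbenzoyl]oxy}-2-hydroxy-3,6-dimethylbenzoate | COC(=O)c1c(C)cc(OC(=O)c2c(C)cc(OC)c(C(=O)OCc3ccccc3)c2O)c(C)c1O
A4 | alternative 2 | methyl 4-(but-2-ynoyloxy)-2-hydroxy-3,6-dimethylbenzoate | COC(=O)c1c(C)cc(OC(=O)C#CC)c(C)c1O
A5 | alternative 2 | benzyl 2-[(benzyloxy)(trimethylsilyloxy)methylidene]-3-methoxybut-3-enoate (double-bond geometry not defined) | C=C(OC)C(C(=O)OCc1ccccc1)=C(OCc1ccccc1)O[Si](C)(C)C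
A6 | alternative 3 | methyl 4-{[2-(benzyloxy)-3-(benzyloxycarbonyl)-4-methoxy-6-methylbenzoyl]oxy}-2-hydroxy-3,6-dimethylbenzoate | COC(=O)c1c(C)cc(OC(=O)c2c(C)cc(OC)c(C(=O)OCc3ccccc3)c2OCc2ccccc2)c(C)c1O
A7 | alternative 3 | benzyl 2-(benzyloxy)-3-bromo-6-methoxy-4-methylbenzoate | Brc1c(C)cc(OC)c(C(=O)OCc2ccccc2)c1OCc1ccccc1
A8 | alternative 3 | carbon monoxide | [C-]#[O+]
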